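Count in mM of electrophile, one side product weighing two.

    nucleophile + acid set free ⇌ protonated nucleophile, settled at all times (K1 = 1.40 × 10⁵ /M)
    solid nucleophile ⇌ nucleophile, rate k2*(cs2 - [nucleophile]) while solid is left; crystals form when [nucleophile] > cs2 (cs2 = 8.7 mM, k2 = 0.00285 /min)
    electrophile + target → side product (k3 = 0.0922 /M/min)
    electrophile + nucleophile → acid set free + target (k4 = 0.0582 /M/min)
    acid set free + free base ⇌ salt of the base, settled at all times (K5 = 3.8 × 10⁶ /M)

electrophile 10 mM; free base 2.00 equiv; solid nucleophile 1.00 equiv; time 10 d

- part of the electrophile that has reacted at 10 d
- share of free nucleophile in free nucleophile and protonated nucleophile together, at 10 d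

- in percentages every species weighs as the electrophile in it: one side product counts as two
- as a solid, counted per litre of solution: solid nucleophile
- at the start none of the solid nucleophile is in solution
- run time (flask): 10 d

**Curve's start.** Nucleophile enters at 35.7 mM/d with a time of 0.244 d, short against 10 d, so you may reckon the charge as dissolved. Let b be the fraction of nucleophile left and p the target, as a fraction of the charge. Electrophile stands in both of its rates, so it and time cancel from their ratio, the selectivity factor s = 1.58, and p = (b − b^s)/(s − 1). The curve starts with one target per nucleophile used.

**Crest and level.** In this reckoning target is made as fast as it is lost at b = 0.455, where it crests at 28.7%. Set the electrophile left to zero in its balance, target plus twice the side product: b = (1 − p)/2. Starting from the crest, b is 0.356, p is 27.6%, and b becomes 0.362. The nucleophile spent then equals the end acid, the acid set free counted together with the salt of the base and the protonated nucleophile, 6.38 mM.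

**Two answers.** At those levels, electrophile decays at 0.670 /d. Held over the whole time, that gives 99.9%. The end acid is less than the free base charged, and the two fast balances, with the end acid counted as salt of the base, give 98.3%.

**Forecast.** It gave 99.9% (99.5% to 100%) and 98.3% (98.1% to 98.5%): “The two equivalents of base stay in excess”.

**Simulation.** This flask gives 99.9% and 98.3%.

**Less base.** This flask ends with 6.29 mM of salt of the base, beside the reckoned end acid of 6.38 mM. The neighbouring flask charges 0.500 equiv of free base, or 5.00 mM, less than this flask's end acid. Carry that end acid over as an estimate and let the free base take up its whole charge: about 1.38 mM falls to the nucleophile, out of 3.62 mM reckoned left, so about 61.8% stays free. That neighbouring flask gives 62.1%, with 2.38 mM of nucleophile, 1.45 mM of protonated nucleophile and 5.7% of its free base still free.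

(All constants belong to no real substance; what happens was integrated by code.)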